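Nucleophile and electrophile are never destroyed; they only change company, so one balance for each holds at every moment in any stirred flask of constant volume.

| setting | birch | ash | cedar | red | green | grey | violet |
|---|---|---|---|---|---|---|---|
| electrophile | 20 mM | 10 mM | 40 mM | 20 mM (fed, over 4.0 h) | 20 mM (in portions, 3, over 4.0 h) | 20 mM (fed, over 4.0 h) | 20 mM |
| nucleophile | 16 mM | 16 mM | 16 mM | 16.0 mM | 16.0 mM | 16.0 mM | 16.0 mM |
| free base | 20 mM | 20 mM | 20 mM | 20.0 mM | 20.0 mM | 20.0 mM | 20.0 mM (fed, over 4.0 h) |
| protic impurity | 1 mM | 1 mM | 1 mM | 1.00 mM | 1.00 mM | 1.00 mM | 1.00 mM |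
| temperature | 0 °C | 11 °C | 0 °C | 5 °C | 5 °C |  | 5 °C |
| remark | run made earlier | run made earlier | run made earlier | all else is in the flask from the start; the feed brings no volume worth counting | first portion at the start, last at 4.0 h | the addition at −25 °C, then warmed to 5 °C; the feed brings no volume worth counting | all else is in the flask from the start; the feed brings no volume worth counting |
| time |  |  |  | 10 h | 10 h | 10 h | 10 h |

| run | time / h | target / % | electrophile / % |
|---|---|---|---|
| birch | 0.833 | 63.7 | 12.6 |
| birch | 1.33 | 60.1 | 6.3 |
| birch | 2.00 | 56.9 | 5.3 |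
| birch | 4.00 | 55.8 | 2.3 |
| birch | 6.00 | 54.0 | 0 |
| birch | 10.0 | 54.3 | 0.5 |
| ash | 2.00 | 58.0 | 1.2 |
| ash | 4.00 | 42.6 | 0.2 |
| ash | 6.00 | 38.0 | 0 |
| ash | 8.00 | 37.9 | 0.4 |
| ash | 10.0 | 33.7 | 0 |
| ash | 12.0 | 32.8 | 0 |
| cedar | 0.833 | 18.7 | 38.5 |
| cedar | 2.50 | 6.0 | 25.7 |
| cedar | 4.00 | 3.6 | 22.4 |
| cedar | 6.00 | 1.5 | 21.4 |
| cedar | 10.0 | 0.7 | 18.4 |
| cedar | 12.0 | 1.0 | 18.1 |

(readings scatter by 1 percentage point)



- the flask with the highest amount of target, in percent of the electrophile charged ("all alike" if they lie within 1.5 percentage points) (red / green / grey / violet / all alike)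
- final target, as a percentage of the electrophile charged, in red
- final target, as a percentage of the electrophile charged, in green
- final target, as a percentage of the electrophile charged, in grey
- final target, as a percentage of the electrophile charged, in violet

The readings tell me which companies exist. Cedar ends with 32.8 mM of electrophile consumed on 16 mM of nucleophile, so a second electrophile goes onto target, giving what I call side product. In ash, target falls from 58.0% to 32.8% while electrophile reads 0% at the end, so nucleophile attacks target too, giving over-reaction product.

Now I count units, with electrophile and nucleophile both used up: target holds one of each, side product two electrophiles and one nucleophile, over-reaction product two nucleophiles and one electrophile. Side product cancels, and c(target) = 2·c(nucleophile charged) − c(electrophile charged) + c(quenched substrate) − 3·c(over-reaction product). With the protic impurity wholly quenched, the first terms make the target ceiling 13.0 mM, or 65.0% of the electrophile charged. I need compute only the correction. Birch's last reading puts it at about 0.713 mM.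

Turned round: for the flasks to come out alike, their over-reaction products would have to agree within 0.5 percentage points. Red stands far from that, since its feed keeps nucleophile and target together for 4.0 h, longer than the 0.833 h by which birch's electrophile reads 12.6%. Scaling birch's loss by that ratio, I reckon 3.43 mM for red, hence 13.6% target. Grey I expect higher, with its feed at −25 °C, but I have no number for it.

The forecast takes 2.3 mM for red, not my figure, and says 28% for red, 20% for green, 49% for grey and 53% for violet, holding that “violet behaves like a batch run”; its choice is violet.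

The flasks give 20.0% in red, 15.9% in green, 52.6% in grey and 29.0% in violet, so grey leads.

electrophile + nucleophile → acid set free + target (k = 22.5 L mol⁻¹ min⁻¹, Ea = 52.0 kJ mol⁻¹); nucleophile + acid set free ⇌ protonated nucleophile, settled at all times (K = 1.52 × 10⁵ L mol⁻¹, ΔH = 6.00 kJ mol⁻¹); acid set free + free base ⇌ salt of the base, settled at all times (K = 3.40 × 10⁶ L mol⁻¹, ΔH = −18.0 kJ mol⁻¹); electrophile + target → side product (k = 1.17 L mol⁻¹ min⁻¹, Ea = 45.0 kJ mol⁻¹); electrophile + protic impurity → quenched substrate (k = 2.41 L mol⁻¹ min⁻¹, Ea = 47.0 kJ mol⁻¹); nucleophile + target → over-reaction product (k = 0.657 L mol⁻¹ min⁻¹, Ea = 54.0 kJ mol⁻¹); (constants at 5 °C) Grey holds 3.42% of over-reaction product, and the ceiling less 3 points for each gives 54.7% against its 52.6%; red's 15.5% gives 18.5% against 20.0%. In grey at 2.53 h, electrophile uses target 1.7 times as fast as nucleophile does. At 10.0 h that ratio of rates in grey stands higher, at 14.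

The readings were computed with constants of no real substance.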